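**Retrosynthetic overview**

1. Target 18 ⇐ Stille vinylation (C13–C14) of the (12Z)-13-iodoalkene diacetate 16; the acetates go on one step earlier (15 → 16), after the acetonide is removed at the iodide stage (14 → 15).
2. 14 ⇐ Z-selective iodo-Wittig olefination (C12=C13) of lactol 13 ⇐ reduction of the bicyclic hydroxy ester 12.
3. 12 ⇐ acyclic triene 11: both rings close in one cathodic cobalt-hydride HAT radical cascade, ring A first (C4–C5, 6-endo), then ring B (C9–C10, 6-exo Giese); C5, C9 and C10 are set by the C6/C7/C8 triad.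
4. 11 ⇐ methyl ketone 8 + methyl propiolate 9 (chelation-controlled C8–C9 bond, then trans-reduction of the alkyne).
5. 8 ⇐ dimethyl L-tartrate acetonide 1 (supplies C6 and C7) + homoprenyl bromide 4 (half-reduction, dibromoolefination, double Negishi coupling, ester to methyl ketone).

Assumption: compounds 1, 4, 9, 17 and all reagents are bought; carbon atoms of all intermediates carry the labdane numbers of the target (C1–C20).

**Step 1**
Reactants: 1 dimethyl (4R,5R)-2,2-dimethyl-1,3-dioxolane-4,5-dicarboxylate (dimethyl 2,3-O-isopropylidene-L-tartrate)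
Product: 2 methyl (4R,5R)-5-formyl-2,2-dimethyl-1,3-dioxolane-4-carboxylate
Conditions: i-Bu2AlH (1.05 equiv), toluene, −78 °C; aqueous work-up; used crude
Reagents that add atoms: none
Why: Half-reduction of one of two homotopic esters (C2 symmetry) with i-Bu2AlH, whose tetrahedral aluminate is stable at −78 °C and releases the aldehyde only on work-up; no stereocentre is touched.

**Step 2**
Reactants: 2 methyl (4R,5R)-5-formyl-2,2-dimethyl-1,3-dioxolane-4-carboxylate
Product: 3 methyl (4R,5S)-5-(2,2-dibromoethenyl)-2,2-dimethyl-1,3-dioxolane-4-carboxylate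
Conditions: CBr4 (2 equiv), PPh3 (2 equiv), Zn (2 equiv), CH2Cl2, 0 °C → rt
Reagents that add atoms: carbon tetrabromide, BrC(Br)(Br)Br
Why: Corey–Fuchs (Ramirez) dibromoolefination with Ph3P=CBr2 under zinc-buffered neutral conditions that do not epimerise the α-alkoxy centre.

**Step 3**
Reactants: 3 methyl (4R,5S)-5-(2,2-dibromoethenyl)-2,2-dimethyl-1,3-dioxolane-4-carboxylate; 4 5-bromo-2-methylpent-2-ene (homoprenyl bromide)
Product: 6 methyl (4R,5S)-5-[(1E)-2,6-dimethylhepta-1,5-dien-1-yl]-2,2-dimethyl-1,3-dioxolane-4-carboxylate, via bromoalkene ester 5 (not isolated)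
Conditions: 4, Zn, LiCl, THF, 40 °C (gives the alkylzinc bromide); 3, PdCl2(DPEphos) (5 mol %), THF, 0 → 23 °C; then MeZnCl (2 equiv), Pd(t-Bu3P)2 (5 mol %), 23 → 45 °C
Reagents that add atoms: methylzinc chloride, C[Zn]Cl
Why: Two Negishi couplings in one pot: oxidative addition first takes the less hindered C–Br trans to the dioxolane (trans-selective monoalkylation), and the second coupling under Pd(t-Bu3P)2 goes with retention, so the methyl ends cis to C6 (E alkene).

**Step 4**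
Reactants: 6 methyl (4R,5S)-5-[(1E)-2,6-dimethylhepta-1,5-dien-1-yl]-2,2-dimethyl-1,3-dioxolane-4-carboxylate
Product: 8 1-[(4R,5S)-5-[(1E)-2,6-dimethylhepta-1,5-dien-1-yl]-2,2-dimethyl-1,3-dioxolan-4-yl]ethan-1-one, via Weinreb amide 7 (not isolated)
Conditions: MeNH(OMe)·HCl (1.5 equiv), i-PrMgCl (3 equiv), THF, −20 °C; then MeMgBr (3 equiv), −20 → 0 °C
Reagents that add atoms: methylmagnesium bromide, C[Mg]Br; N,O-dimethylhydroxylamine hydrochloride, CNOC.Cl (its atoms stay in 7 only)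
Why: One-pot Weinreb ketone synthesis: the magnesium amide turns the ester into the N-methoxy-N-methylamide, whose chelated adduct with MeMgBr stops at the ketone; C7 is not epimerised at low temperature (trans-dioxolane is also the stable isomer).

**Step 5**
Reactants: 8 1-[(4R,5S)-5-[(1E)-2,6-dimethylhepta-1,5-dien-1-yl]-2,2-dimethyl-1,3-dioxolan-4-yl]ethan-1-one; 9 methyl propiolate
Product: 10 methyl (4R)-4-[(4R,5S)-5-[(1E)-2,6-dimethylhepta-1,5-dien-1-yl]-2,2-dimethyl-1,3-dioxolan-4-yl]-4-hydroxypent-2-ynoate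
Conditions: 9 (1.5 equiv), LiN(SiMe3)2, THF, −78 °C; MgBr2·OEt2 (2 equiv); then 8 in CH2Cl2, −78 → −40 °C
Reagents that add atoms: none
Why: Cram-chelate addition of the acetylide: magnesium bridges the ketone oxygen and O7, the nucleophile attacks C8 from the face opposite C6, giving the 7,8-syn (threo) tertiary alcohol (8R).

**Step 6**
Reactants: 10 methyl (4R)-4-[(4R,5S)-5-[(1E)-2,6-dimethylhepta-1,5-dien-1-yl]-2,2-dimethyl-1,3-dioxolan-4-yl]-4-hydroxypent-2-ynoate
Product: 11 methyl (2E,4R)-4-[(4R,5S)-5-[(1E)-2,6-dimethylhepta-1,5-dien-1-yl]-2,2-dimethyl-1,3-dioxolan-4-yl]-4-hydroxypent-2-enoate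
Conditions: NaAlH2(OCH2CH2OMe)2 (Red-Al, 1.6 equiv), THF, −72 °C, 30 min; aqueous work-up
Reagents that add atoms: none
Why: Hydroxyl-directed trans-hydroalumination of the γ-hydroxy ynoate (Red-Al reduction of a propargylic alcohol) gives only the E-enoate, which cannot close to a butenolide and serves as the Giese acceptor; the ester survives at this temperature.

**Step 7**
Reactants: 11 methyl (2E,4R)-4-[(4R,5S)-5-[(1E)-2,6-dimethylhepta-1,5-dien-1-yl]-2,2-dimethyl-1,3-dioxolan-4-yl]-4-hydroxypent-2-enoate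
Product: 12 methyl (5R,6S,7R,8R,9S,10R)-8-hydroxy-6,7-(isopropylidenedioxy)-13,14,15,16-tetranorlabdan-12-oate
Conditions: CoBr2(glyme) (10 mol %), 4,4'-di-tert-butyl-2,2'-bipyridine (12 mol %), Et3NHBF4 (3 equiv), n-Bu4NBF4 (0.1 M), DMF, 5 mM in 11, undivided cell, Zn anode, Ni-foam cathode, constant current 3 mA (about 3 F/mol), 23 °C
Reagents that add atoms: none
Why: Proposed new method: a cathodically generated trivalent cobalt hydride transfers H• to the electron-rich, unhindered C3=C4 prenyl alkene (C5=C10 is deactivated by the allylic C6–O bond); the tertiary C4 radical closes ring A 6-endo onto C5 anti to C7 (H6 eclipses the alkene to avoid A(1,3) strain with the C10 methyl); the C10 radical then closes ring B 6-exo onto the enoate through a chair with O6, O7 and O8 equatorial and the C8 methyl axial (trans-decalin, C9 side chain equatorial); the α-ester radical is reduced by monovalent cobalt or the cathode and protonated. The closest known chemistry is the iron-hydride/silane HAT-initiated reductive radical polyene cyclisation with Giese termination and cobalt-electrocatalytic HAT functionalisation of alkenes, which has not been shown for a polyene bicyclisation.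

**Step 8**
Reactants: 12 methyl (5R,6S,7R,8R,9S,10R)-8-hydroxy-6,7-(isopropylidenedioxy)-13,14,15,16-tetranorlabdan-12-oate
Product: 13 (5R,6S,7R,8R,9S,10R)-8,12-epoxy-6,7-(isopropylidenedioxy)-13,14,15,16-tetranorlabdan-12-ol (lactol, both C12 epimers)
Conditions: i-Bu2AlH (3 equiv), CH2Cl2, −78 °C; aqueous work-up
Reagents that add atoms: none
Why: Ester-to-lactol reduction: the C8 aluminium alkoxide traps the aldehyde as the five-membered hemiacetal, which stops over-reduction; the acetonide is inert.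

**Step 9**
Reactants: 13 (5R,6S,7R,8R,9S,10R)-8,12-epoxy-6,7-(isopropylidenedioxy)-13,14,15,16-tetranorlabdan-12-ol
Product: 14 (5R,6S,7R,8R,9S,10R,12Z)-13-iodo-6,7-(isopropylidenedioxy)-14,15-dinorlabd-12-en-8-ol
Conditions: [EtPPh3]Br, n-BuLi, THF, 0 °C; I2, −78 °C; NaN(SiMe3)2, −78 → −20 °C; then 13 pre-treated with NaN(SiMe3)2 (1 equiv), −78 → 0 °C
Reagents that add atoms: ethyltriphenylphosphonium bromide, CC[P+](c1ccccc1)(c1ccccc1)c1ccccc1.[Br-]; iodine, II
Why: Stork–Zhao–Wittig olefination of the ring-opened hydroxy aldehyde with Ph3P=C(I)CH3: the kinetic cis-oxaphosphetane places iodine cis to C11, giving the Z trisubstituted vinyl iodide.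

**Step 10**
Reactants: 14 (5R,6S,7R,8R,9S,10R,12Z)-13-iodo-6,7-(isopropylidenedioxy)-14,15-dinorlabd-12-en-8-ol
Product: 15 (5R,6S,7R,8R,9S,10R,12Z)-13-iodo-14,15-dinorlabd-12-ene-6,7,8-triol
Conditions: AcOH/H2O (4:1), 45 °C
Reagents that add atoms: none
Why: Acid-catalysed acetal hydrolysis: the strained trans-fused dioxolane opens under mild aqueous acid, while the vinyl iodide and the tertiary alcohol are inert (the acid-sensitive diene is not yet present).

**Step 11**
Reactants: 15 (5R,6S,7R,8R,9S,10R,12Z)-13-iodo-14,15-dinorlabd-12-ene-6,7,8-triol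
Product: 16 (5R,6S,7R,8R,9S,10R,12Z)-8-hydroxy-13-iodo-14,15-dinorlabd-12-ene-6,7-diyl diacetate
Conditions: Ac2O (6 equiv), pyridine, DMAP (0.2 equiv), CH2Cl2, 0 → 23 °C
Reagents that add atoms: acetic anhydride, CC(=O)OC(C)=O
Why: DMAP-catalysed acetylation takes the two secondary equatorial hydroxyls; the hindered tertiary C8–OH next to the axial methyl is not acylated at room temperature.

**Step 12**
Reactants: 16 (5R,6S,7R,8R,9S,10R,12Z)-8-hydroxy-13-iodo-14,15-dinorlabd-12-ene-6,7-diyl diacetate; 17 tributyl(vinyl)stannane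
Product: 18 (5R,6S,7R,8R,9S,10R,12Z)-8-hydroxylabda-12,14-diene-6,7-diyl diacetate (CNP0537572.1)
Conditions: Pd(PPh3)4 (5 mol %), CuI (20 mol %), DMF, 23 → 40 °C, dark
Reagents that add atoms: none
Why: Stille coupling (zerovalent palladium, copper co-catalysis) replaces iodine by vinyl with retention of alkene geometry under neutral conditions that leave the acetates and the free tertiary alcohol untouched, giving the 12Z diene.

**Compound list**

1 | dimethyl (4R,5R)-2,2-dimethyl-1,3-dioxolane-4,5-dicarboxylate (dimethyl 2,3-O-isopropylidene-L-tartrate) | COC(=O)[C@@H]1OC(C)(C)O[C@H]1C(=O)OC | starting material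
2 | methyl (4R,5R)-5-formyl-2,2-dimethyl-1,3-dioxolane-4-carboxylate | O=C[C@@H]1OC(C)(C)O[C@H]1C(=O)OC | intermediate
3 | methyl (4R,5S)-5-(2,2-dibromoethenyl)-2,2-dimethyl-1,3-dioxolane-4-carboxylate | BrC(Br)=C[C@@H]1OC(C)(C)O[C@H]1C(=O)OC | intermediate
4 | 5-bromo-2-methylpent-2-ene (homoprenyl bromide) | CC(C)=CCCBr | starting material
5 | methyl (4R,5S)-5-[(1Z)-2-bromo-6-methylhepta-1,5-dien-1-yl]-2,2-dimethyl-1,3-dioxolane-4-carboxylate | CC(C)=CCC/C(Br)=C/[C@@H]1OC(C)(C)O[C@H]1C(=O)OC | intermediate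
6 | methyl (4R,5S)-5-[(1E)-2,6-dimethylhepta-1,5-dien-1-yl]-2,2-dimethyl-1,3-dioxolane-4-carboxylate | CC(C)=CCC/C(C)=C/[C@@H]1OC(C)(C)O[C@H]1C(=O)OC | intermediate
7 | (4R,5S)-5-[(1E)-2,6-dimethylhepta-1,5-dien-1-yl]-N-methoxy-N,2,2-trimethyl-1,3-dioxolane-4-carboxamide | CC(C)=CCC/C(C)=C/[C@@H]1OC(C)(C)O[C@H]1C(=O)N(C)OC | intermediate
8 | 1-[(4R,5S)-5-[(1E)-2,6-dimethylhepta-1,5-dien-1-yl]-2,2-dimethyl-1,3-dioxolan-4-yl]ethan-1-one | CC(C)=CCC/C(C)=C/[C@@H]1OC(C)(C)O[C@H]1C(C)=O | intermediate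
9 | methyl propiolate (methyl prop-2-ynoate) | C#CC(=O)OC | starting material
10 | methyl (4R)-4-[(4R,5S)-5-[(1E)-2,6-dimethylhepta-1,5-dien-1-yl]-2,2-dimethyl-1,3-dioxolan-4-yl]-4-hydroxypent-2-ynoate | CC(C)=CCC/C(C)=C/[C@@H]1OC(C)(C)O[C@H]1[C@](C)(O)C#CC(=O)OC | intermediate
11 | methyl (2E,4R)-4-[(4R,5S)-5-[(1E)-2,6-dimethylhepta-1,5-dien-1-yl]-2,2-dimethyl-1,3-dioxolan-4-yl]-4-hydroxypent-2-enoate | CC(C)=CCC/C(C)=C/[C@@H]1OC(C)(C)O[C@H]1[C@](C)(O)/C=C/C(=O)OC | intermediate
12 | methyl (5R,6S,7R,8R,9S,10R)-8-hydroxy-6,7-(isopropylidenedioxy)-13,14,15,16-tetranorlabdan-12-oate (trans-decalin, C9–CH2CO2Me) | COC(=O)C[C@@H]1[C@@](C)(O)[C@H](O3)[C@@H](OC3(C)C)[C@@H]2C(C)(C)CCC[C@]21C | intermediate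
13 | (5R,6S,7R,8R,9S,10R)-8,12-epoxy-6,7-(isopropylidenedioxy)-13,14,15,16-tetranorlabdan-12-ol (lactol, C12 epimers) | OC1C[C@@H]2[C@@](C)(O1)[C@H](O3)[C@@H](OC3(C)C)[C@@H]4C(C)(C)CCC[C@]42C | intermediate
14 | (5R,6S,7R,8R,9S,10R,12Z)-13-iodo-6,7-(isopropylidenedioxy)-14,15-dinorlabd-12-en-8-ol | I/C(C)=C\C[C@@H]1[C@@](C)(O)[C@H](O3)[C@@H](OC3(C)C)[C@@H]2C(C)(C)CCC[C@]21C | intermediate
15 | (5R,6S,7R,8R,9S,10R,12Z)-13-iodo-14,15-dinorlabd-12-ene-6,7,8-triol | I/C(C)=C\C[C@@H]1[C@@](C)(O)[C@H](O)[C@@H](O)[C@@H]2C(C)(C)CCC[C@]21C | intermediate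
16 | (5R,6S,7R,8R,9S,10R,12Z)-8-hydroxy-13-iodo-14,15-dinorlabd-12-ene-6,7-diyl diacetate | I/C(C)=C\C[C@@H]1[C@@](C)(O)[C@H](OC(C)=O)[C@@H](OC(C)=O)[C@@H]2C(C)(C)CCC[C@]21C | intermediate
17 | tributyl(vinyl)stannane | C=C[Sn](CCCC)(CCCC)CCCC | starting material
18 | (5R,6S,7R,8R,9S,10R,12Z)-8-hydroxylabda-12,14-diene-6,7-diyl diacetate (CNP0537572.1) | C=C/C(C)=C\C[C@@H]1[C@@](C)(O)[C@H](OC(C)=O)[C@@H](OC(C)=O)[C@@H]2C(C)(C)CCC[C@]21C | target

**Step count**

Total: 12 steps. Longest linear sequence: 12 steps (1 → 18); 4, 9 and 17 are bought.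

**Three steps most likely to fail, with fallbacks**

Step 7 (the new electrochemical bicyclisation). Likely failure modes are hydrogen evolution or simple hydrogenation outrunning the slow 6-endo closure, HAT to the C5=C10 alkene or the enoate, and imperfect facial control at C5 in the first ring closure. The fallback sets out from 11 and comes back at 12. It gives up the electrode and the cobalt hydride and runs the cascade as a thermal, silane-driven iron-hydride HAT reaction: Fe(acac)3 (1 equiv), PhSiH3 (3 equiv), EtOH/ethylene glycol, 60 °C. This is the known reductive radical polyene cyclisation with Giese termination used for trans-decalin terpenoids. New compounds on this path: none F0.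

Step 5 (C8 by chelation control). A lithium/magnesium acetylide may chelate poorly and give a low 8R:8S ratio. The fallback sets out from 8 and comes back at 11, bypassing 10 and step 6. Vinylmagnesium bromide (CH2=CHMgBr, with MgBr2·OEt2 in CH2Cl2/Et2O at −78 °C) is a true Grignard reagent with reliable Cram-chelate selectivity. It gives (2R)-2-[(4R,5S)-5-[(1E)-2,6-dimethylhepta-1,5-dien-1-yl]-2,2-dimethyl-1,3-dioxolan-4-yl]but-3-en-2-ol F1. Cross-metathesis of its vinyl group with methyl acrylate (second-generation Hoveyda–Grubbs catalyst, CH2Cl2, 40 °C) then gives the E-enoate 11 directly. The trisubstituted alkenes are slow metathesis partners, and ring closure onto C5 is disfavoured by the trans-dioxolane.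

Step 9 (iodo-Wittig on a lactol). The iodo ylide is fragile, the lactol must open, and Z:E may be modest. The fallback sets out from 13 and comes back at 18.
- Corey–Fuchs olefination (CBr4, PPh3, Zn) gives (5R,6S,7R,8R,9S,10R)-13,13-dibromo-6,7-(isopropylidenedioxy)-14,15,16-trinorlabd-12-en-8-ol F2.
- Trans-selective Negishi mono-methylation (MeZnCl, PdCl2(DPEphos)) gives (5R,6S,7R,8R,9S,10R,12Z)-13-bromo-6,7-(isopropylidenedioxy)-14,15-dinorlabd-12-en-8-ol F3.
- AcOH/H2O then gives (5R,6S,7R,8R,9S,10R,12Z)-13-bromo-14,15-dinorlabd-12-ene-6,7,8-triol F4.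
- Ac2O/pyridine/DMAP gives (5R,6S,7R,8R,9S,10R,12Z)-13-bromo-8-hydroxy-14,15-dinorlabd-12-ene-6,7-diyl diacetate F5.
- Stille coupling of F5 with 17 (Pd(t-Bu3P)2, CuI, DMF) gives 18.

**Further compounds**

F0 | step 7 | none | none
F1 | step 5 | (2R)-2-[(4R,5S)-5-[(1E)-2,6-dimethylhepta-1,5-dien-1-yl]-2,2-dimethyl-1,3-dioxolan-4-yl]but-3-en-2-ol | CC(C)=CCC/C(C)=C/[C@@H]1OC(C)(C)O[C@H]1[C@](C)(O)C=C
F2 | step 9 | (5R,6S,7R,8R,9S,10R)-13,13-dibromo-6,7-(isopropylidenedioxy)-14,15,16-trinorlabd-12-en-8-ol | BrC(Br)=CC[C@@H]1[C@@](C)(O)[C@H](O3)[C@@H](OC3(C)C)[C@@H]2C(C)(C)CCC[C@]21C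
F3 | step 9 | (5R,6S,7R,8R,9S,10R,12Z)-13-bromo-6,7-(isopropylidenedioxy)-14,15-dinorlabd-12-en-8-ol | Br/C(C)=C\C[C@@H]1[C@@](C)(O)[C@H](O3)[C@@H](OC3(C)C)[C@@H]2C(C)(C)CCC[C@]21C
F4 | step 9 | (5R,6S,7R,8R,9S,10R,12Z)-13-bromo-14,15-dinorlabd-12-ene-6,7,8-triol | Br/C(C)=C\C[C@@H]1[C@@](C)(O)[C@H](O)[C@@H](O)[C@@H]2C(C)(C)CCC[C@]21C
F5 | step 9 | (5R,6S,7R,8R,9S,10R,12Z)-13-bromo-8-hydroxy-14,15-dinorlabd-12-ene-6,7-diyl diacetate | Br/C(C)=C\C[C@@H]1[C@@](C)(O)[C@H](OC(C)=O)[C@@H](OC(C)=O)[C@@H]2C(C)(C)CCC[C@]21C
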